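The runs are simulated from invented constants, and the scatter is random.

The ratio of D to G charged, 27.4, is the count of turnovers each G owes if the D charged becomes Z, so the pace of one G is the quantity to read.

- alpha: D 0.074 M; Q 0.0888 M; J 1.48 mM; G 2.7 mM; the very flask that is asked about, followed so far
- flask: D 0.074 M; Q 0.0888 M; J 1.48 mM; G 2.7 mM; volume of the second phase over the first 1.0

alpha run (percent of the D charged)

| time / min | Z / % | D / % |
|---|---|---|
| 3.00 | 2.2 | 97.4 |
| 8.00 | 6.3 | 92.3 |
| 15.0 | 11.5 | 86.8 |
| 25.0 | 19.5 | 78.8 |

(scatter of a reading: 0.3 percentage points)

- charges count per volume of the first phase; a concentration in a rate is the amount of a species over the volume of its own phase; every rate counts per litre of the first phase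
- the earlier runs hold the two phases in the same ratio of volumes as the flask asked about
- no earlier run changes the charge of G; that part of a forecast is a guess

1. apparent order in G when 20% of the D are converted (percent change of the rate of making Z for one percent more G charged)

For a quick number: in the alpha run, which is this same flask followed so far, Z gains 13 percentage points of the D charged between 8.00 min and 25.0 min, while D falls from 92.3% to 78.8% and the gain per minute shows no matching fall. That gain gives the turnovers per hour of each G charged, the turnover frequency, 12.8 h⁻¹. My own reckoning takes this pace as belonging to each G separately, so that more G brings proportionally more Z and the order is one, though with G never varied this stays a guess. The forecast gives 1.1, with a wide range, and reasons that “If the catalyst is simply saturated, the order is about 1”.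

The flask gives 1.0.

    D + X → Z + G (k = 300 M⁻¹ min⁻¹)
    G + Q ⇌ X + E (K = 0.400, k = 2.60 M⁻¹ min⁻¹)
    D + J → L (k = 1.50 M⁻¹ min⁻¹)

At 1.00 h the flask holds 98.8% of its catalyst as G, the resting state. Held at 12.8 h⁻¹, each G charged would make 25.6 turnovers by 2.00 h, which is 93.2% of the D charged as Z, but the flask holds less, 67.0%, and at 2.05 h its rate stands at 0.49 of the rate when 20% of the D are converted.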